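Ring B (C5–C6–C7–C8–C9–C10, labdane numbering) is made by one-carbon enlargement of a cyclopentane. (+)-Sclareolide supplies ring A and the C5, C9 and C10 stereocentres. Its own ring B is cut at C7–C8 (ozonolysis of the Δ7 olefin) and re-closed from C6 to C8 (aldol condensation) to a B-nor enal with C7 as an exocyclic formyl carbon. α-Face dihydroxylation gives a tertiary α-hydroxy aldehyde, whose α-ketol shift moves C8 from C6 to C7. This single step forms the six-membered ring and the contiguous C6 (ketone), C7 (carbinol), C8 (tertiary carbinol) oxygen triad that the target carries. Reduction, side-chain olefination and 7-O-acetylation finish the route.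

Key step: step 5

Remark: labdane numbering is kept for every intermediate, also the ring-contracted ones (C17 = methyl on C8, C20 = methyl on C10, C11/C12 = side chain); the target is read as (12E)-labda-12,14-diene-6β,7β,8α-triol 7-acetate, normal (5S,10S) series.

Step 1
Reactants: 1 (+)-sclareolide
Product: 3 methyl 13,14,15,16-tetranorlabd-7-en-12-oate, via Δ7 acid 2 (not isolated)
Conditions: conc. H2SO4, MeOH, 0 °C → rt, stopped at full conversion of 1
Reagents that add atoms: methanol, CO
Why: E1 opening of the tertiary C8–O lactone bond gives the C8 cation, which should lose the accessible axial 7-H under kinetic control (acid-mediated dehydration) before Fischer esterification of the acid in the same pot; no stereocentre is formed, and the Δ8(9)/Δ8(17) isomers expected as by-products are to be removed on AgNO3–silica.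

Step 2
Reactants: 3 methyl 13,14,15,16-tetranorlabd-7-en-12-oate
Product: 5 methyl 7,8-dioxo-7,8-seco-13,14,15,16-tetranorlabdan-12-oate, via ozonide 4 (not isolated)
Conditions: O3, CH2Cl2, −78 °C; then Me2S, −78 °C → rt
Reagents that add atoms: ozone, [O-][O+]=O
Why: Ozonolysis with reductive work-up cleaves the only C=C (C7=C8) to the C7 aldehyde and the C8 methyl ketone, and the neutral work-up should leave C9 (α to the new ketone) untouched.

Step 3
Reactants: 5 methyl 7,8-dioxo-7,8-seco-13,14,15,16-tetranorlabdan-12-oate
Product: 7 methyl 7-oxo-8(7→6)-abeo-13,14,15,16-tetranorlabd-6(8)-en-12-oate, via aldol adduct 6 (not isolated)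
Conditions: Bn2NH·CF3CO2H (cat.), benzene, 50 °C
Reagents that add atoms: none
Why: Intramolecular aldol condensation under secondary-ammonium catalysis: the aldehyde enamine attacks the methyl ketone through C6 (5-(enolexo)-exo-trig closure of the C5–C6–C8–C9–C10 ring) and E1cB loss of water gives the conjugated enal; this catalysis favours the aldehyde-enamine mode over ketone-enolate attack on the aldehyde, and no stereocentre is formed.

Step 4
Reactants: 7 methyl 7-oxo-8(7→6)-abeo-13,14,15,16-tetranorlabd-6(8)-en-12-oate
Product: 8 methyl 6α,8α-dihydroxy-7-oxo-8(7→6)-abeo-13,14,15,16-tetranorlabdan-12-oate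
Conditions: OsO4 (5 mol %), NMO, citric acid, t-BuOH–H2O, rt
Reagents that add atoms: osmium tetroxide, O=[Os](=O)(=O)=O; N-methylmorpholine N-oxide, C[N+]1([O-])CCOCC1; water, O
Why: Catalytic osmium tetroxide syn-dihydroxylation under the acidic protocol for electron-poor olefins; OsO4 should add to the α face of the cyclopentene, anti to the angular C10 methyl and the C9 β side chain, setting 6α-OH and 8α-OH/8β-CH3 together.

Step 5
Reactants: 8 methyl 6α,8α-dihydroxy-7-oxo-8(7→6)-abeo-13,14,15,16-tetranorlabdan-12-oate
Product: 9 methyl 7β,8α-dihydroxy-6-oxo-13,14,15,16-tetranorlabdan-12-oate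
Conditions: DBU (0.2 equiv), CH2Cl2, 0 °C → rt
Reagents that add atoms: none
Why: DBU ionises the C6–OH (α to the formyl group, the most acidic hydroxyl) and the alkoxide undergoes the α-ketol (acyloin) rearrangement: the C6–C8 bond, aligned with the formyl π* orbital, shifts suprafacially from C6 to C7 while O6 becomes the C6 ketone, the same reaction type as the D-homoannulation of 17-hydroxy-17-acyl steroids. The six-membered ring C5–C6–C7–C8–C9–C10 therefore closes by one-carbon enlargement of the cyclopentane C5–C6–C8–C9–C10 (the exocyclic C7 is inserted between C6 and C8 by a [1,2]-shift, not by an end-to-end cyclisation), driven by aldehyde-to-ketone conversion and the change from cyclopentane to chair cyclohexane. C8 migrates with retention, so the 8α-OH/8β-CH3 centre from the dihydroxylation is carried over unchanged; the new C7 centre is controlled by the anti arrangement of the C6–O⁻ and C7=O dipoles in the alkoxide, which should place O7 on the β face (equatorial), and this is also expected to be the thermodynamic epimer because C7 is enolisable; C5, now α to the ketone, should stay trans (5α). The step needs C8 and not C5 to migrate: C8 is fully substituted and oxygen-bearing, and a shift of C5 would only give the tautomeric α-ketol of the same decalin, which enediol equilibration should funnel to 9. It also needs the shift to outrun retro-aldol opening through a C8 alkoxide, which the weak amidine base should secure because it ionises only the far more acidic O6–H.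

Step 6
Reactants: 9 methyl 7β,8α-dihydroxy-6-oxo-13,14,15,16-tetranorlabdan-12-oate
Product: 10 8α,12-epoxy-13,14,15,16-tetranorlabdane-6β,7β,12-triol
Conditions: DIBAL-H (5 equiv), CH2Cl2, −78 °C; MeOH, then aq. Rochelle salt
Reagents that add atoms: none
Why: Hydride reduction: the C6 ketone should be attacked from the α face because the axial β approach is blocked by the syn-axial C10 and C4β methyls, giving the axial 6β-alcohol, while the ester stops at the aldehyde stage at −78 °C and is captured by the 8α-OH as the five-membered lactol (any 8,12-lactone formed earlier would give the same lactol).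

Step 7
Reactants: 10 8α,12-epoxy-13,14,15,16-tetranorlabdane-6β,7β,12-triol; 11 2-(triphenylphosphoranylidene)propanal
Product: 12 (12E)-6β,7β,8α-trihydroxy-15-norlabd-12-en-14-al
Conditions: toluene, 90 °C
Reagents that add atoms: 2-(triphenylphosphoranylidene)propanal, CC(C=O)=P(c1ccccc1)(c1ccccc1)c1ccccc1
Why: Wittig olefination of the lactol through its open hydroxy-aldehyde form; the stabilised ylide should give the (E)-trisubstituted enal, and the neutral conditions should suppress oxa-Michael addition of the 8-OH to C12.

Step 8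
Reactants: 12 (12E)-6β,7β,8α-trihydroxy-15-norlabd-12-en-14-al
Product: 13 (12E)-labda-12,14-diene-6β,7β,8α-triol
Conditions: Ph3PCH3Br, KHMDS, THF, 0 °C; then 12, −78 → 0 °C (excess ylide)
Reagents that add atoms: methyltriphenylphosphonium bromide, C[P+](c1ccccc1)(c1ccccc1)c1ccccc1.[Br-]
Why: Wittig methylenation of the enal carbonyl (fast 1,2-addition at low temperature, tolerant of the free hydroxyls with excess ylide) should complete the 12,14-diene without touching the C12=C13 geometry.

Step 9
Reactants: 13 (12E)-labda-12,14-diene-6β,7β,8α-triol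
Product: 14 (12E)-labda-12,14-diene-6β,7β,8α-triol 7-acetate
Conditions: Ac2O, pyridine, CH2Cl2, 0 °C → rt
Reagents that add atoms: acetic anhydride, CC(=O)OC(C)=O
Why: Site-selective O-acylation: only the equatorial secondary 7β-OH should react without DMAP, since the axial 6β-OH is shielded by the syn-axial C10/C4β methyls and the 8α-OH is tertiary.

Compound list
1 | (+)-sclareolide (13,14,15,16-tetranorlabdano-12,8α-lactone; 5α-H, 9α-H, 10β-CH3) | O=C1C[C@H]2[C@](C)(O1)CC[C@H]3C(C)(C)CCC[C@@]32C | starting material
2 | 13,14,15,16-tetranorlabd-7-en-12-oic acid (5α-H, 9α-H, 10β-CH3; not isolated) | OC(=O)C[C@H]1C(C)=CC[C@H]2C(C)(C)CCC[C@@]21C | intermediate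
3 | methyl 13,14,15,16-tetranorlabd-7-en-12-oate (5α-H, 9α-H, 10β-CH3) | COC(=O)C[C@H]1C(C)=CC[C@H]2C(C)(C)CCC[C@@]21C | intermediate
4 | 7,8-ozonide of 3 (1,2,4-trioxolane across C7 and C8, C7/C8 epimers; not isolated) | COC(=O)C[C@H]1C2(C)OOC(O2)C[C@H]3C(C)(C)CCC[C@@]31C | intermediate
5 | methyl 7,8-dioxo-7,8-seco-13,14,15,16-tetranorlabdan-12-oate (ring A with CH2CHO on C5 and CH(COCH3)CH2CO2Me on C10, trans; 5α-H, 9α-H, 10β-CH3) | COC(=O)C[C@@H](C(C)=O)[C@@]1(C)CCCC(C)(C)[C@@H]1CC=O | intermediate
6 | methyl 8-hydroxy-7-oxo-8(7→6)-abeo-13,14,15,16-tetranorlabdan-12-oate (aldol adduct, C6/C8 epimers; not isolated) | COC(=O)C[C@H]1C(C)(O)C(C=O)[C@H]2C(C)(C)CCC[C@@]21C | intermediate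
7 | methyl 7-oxo-8(7→6)-abeo-13,14,15,16-tetranorlabd-6(8)-en-12-oate (B-nor enal: trans-fused hydrindene with C6(CHO)=C8(CH3); 5α-H, 9α-H, 10β-CH3) | COC(=O)C[C@H]1C(C)=C(C=O)[C@H]2C(C)(C)CCC[C@@]21C | intermediate
8 | methyl 6α,8α-dihydroxy-7-oxo-8(7→6)-abeo-13,14,15,16-tetranorlabdan-12-oate (6β-CHO, 8β-CH3; 5α-H, 9α-H, 10β-CH3) | COC(=O)C[C@H]1[C@](C)(O)[C@@](O)(C=O)[C@H]2C(C)(C)CCC[C@@]21C | intermediate
9 | methyl 7β,8α-dihydroxy-6-oxo-13,14,15,16-tetranorlabdan-12-oate (8β-CH3; 5α-H, 9α-H, 10β-CH3) | COC(=O)C[C@H]1[C@](C)(O)[C@@H](O)C(=O)[C@H]2C(C)(C)CCC[C@@]21C | intermediate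
10 | 8α,12-epoxy-13,14,15,16-tetranorlabdane-6β,7β,12-triol (lactol, both C12 epimers) | OC1C[C@H]2[C@](C)(O1)[C@@H](O)[C@@H](O)[C@H]3C(C)(C)CCC[C@@]32C | intermediate
11 | 2-(triphenylphosphoranylidene)propanal | CC(C=O)=P(c1ccccc1)(c1ccccc1)c1ccccc1 | starting material
12 | (12E)-6β,7β,8α-trihydroxy-15-norlabd-12-en-14-al | O=C/C(C)=C/C[C@H]1[C@](C)(O)[C@@H](O)[C@@H](O)[C@H]2C(C)(C)CCC[C@@]21C | intermediate
13 | (12E)-labda-12,14-diene-6β,7β,8α-triol | C=C/C(C)=C/C[C@H]1[C@](C)(O)[C@@H](O)[C@@H](O)[C@H]2C(C)(C)CCC[C@@]21C | intermediate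
14 | (12E)-labda-12,14-diene-6β,7β,8α-triol 7-acetate (5S,6S,7S,8S,9R,10S) | C=C/C(C)=C/C[C@H]1[C@](C)(O)[C@@H](OC(C)=O)[C@@H](O)[C@H]2C(C)(C)CCC[C@@]21C | target

Total step count: 9
Longest linear sequence: 9 steps (from 1)

Steps most likely to fail

Step 5. The alkoxide may open the β-hydroxy aldehyde by retro-aldol fragmentation instead of undergoing the 1,2-shift, which would scramble C8, or prolonged base may drift the product towards its ketol tautomer. The fallback sets out from 8 and runs the shift in the neutral chelate manifold (Al(OtBu)3, toluene, 60 °C), where O6 and the formyl oxygen are held syn on aluminium and no free alkoxide is present. This should give the axial C7 epimer, methyl 7α,8α-dihydroxy-6-oxo-13,14,15,16-tetranorlabdan-12-oate F1, which is then equilibrated at C7 through the enediol by a short contact with K2CO3 in MeOH at 0 °C and comes back to the route at 9.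

Step 4. Osmylation of the tetrasubstituted, electron-poor and hindered enal may stall, or the aldehyde may be over-oxidised through its hydrate. The fallback sets out from 7: Luche reduction (NaBH4, CeCl3, MeOH, −40 °C) gives the allylic alcohol methyl 7-hydroxy-8(7→6)-abeo-13,14,15,16-tetranorlabd-6(8)-en-12-oate F2. Its now electron-rich olefin is dihydroxylated from the α face (OsO4 cat., NMO) to the triol methyl 6α,7,8α-trihydroxy-8(7→6)-abeo-13,14,15,16-tetranorlabdan-12-oate F3. Oxidation of the only primary hydroxyl (TEMPO cat., PhI(OAc)2) comes back to the route at 8.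

Step 1. The C8 cation may be deprotonated at C9 or C17 instead of C7, or the Δ7 olefin may isomerise to the tetrasubstituted Δ8(9) olefin under the acid. The fallback sets out from 1: saponification (KOH, MeOH) gives potassium 8α-hydroxy-13,14,15,16-tetranorlabdan-12-oate F4, and O-methylation (MeI, DMF) gives methyl 8α-hydroxy-13,14,15,16-tetranorlabdan-12-oate F5. Kinetic dehydration (SOCl2, pyridine, −78 °C) should give the exocyclic olefin methyl 13,14,15,16-tetranorlabd-8(17)-en-12-oate F6. A cobalt-hydride (hydrogen-atom-transfer) olefin isomerisation (Co(salen)Cl cat., PhSiH3, benzene, rt) should then move the double bond one position into the ring at the less hindered C7 and comes back to the route at 3.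

Further compounds
F1 | step 5 | methyl 7α,8α-dihydroxy-6-oxo-13,14,15,16-tetranorlabdan-12-oate | COC(=O)C[C@H]1[C@](C)(O)[C@H](O)C(=O)[C@H]2C(C)(C)CCC[C@@]21C
F2 | step 4 | methyl 7-hydroxy-8(7→6)-abeo-13,14,15,16-tetranorlabd-6(8)-en-12-oate | COC(=O)C[C@H]1C(C)=C(CO)[C@H]2C(C)(C)CCC[C@@]21C
F3 | step 4 | methyl 6α,7,8α-trihydroxy-8(7→6)-abeo-13,14,15,16-tetranorlabdan-12-oate | COC(=O)C[C@H]1[C@](C)(O)[C@@](O)(CO)[C@H]2C(C)(C)CCC[C@@]21C
F4 | step 1 | potassium 8α-hydroxy-13,14,15,16-tetranorlabdan-12-oate | [K+].[O-]C(=O)C[C@H]1[C@](C)(O)CC[C@H]2C(C)(C)CCC[C@@]21C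
F5 | step 1 | methyl 8α-hydroxy-13,14,15,16-tetranorlabdan-12-oate | COC(=O)C[C@H]1[C@](C)(O)CC[C@H]2C(C)(C)CCC[C@@]21C
F6 | step 1 | methyl 13,14,15,16-tetranorlabd-8(17)-en-12-oate | COC(=O)C[C@H]1C(=C)CC[C@H]2C(C)(C)CCC[C@@]21C
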